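## Retrosynthetic overview

1. Punaglandin 4 (36) ⇐ chloro dienone 33 (desilylation, diacetylation, acetonide removal) ⇐ ketone 26 by chlorination at C10 and dehydrogenation to C10=C11; C10 is the only enolisable position of 26.
2. The strategy rests on C8 of ring A, which carries the exocyclic C7=C8 alkene and sits between the C9 ketone and the quaternary C12 carbinol. This is the pattern left when C12 shifts from a C9 carbinol onto a C7≡C8 alkyne, so 26 ⇐ 1-alkynylcyclobutanol 25 (C8–C12 bond; ring C9–C10–C11–C12 enlarged to ring A; 7E set).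
3. 25 ⇐ C8–C9 bond: cyclobutanone 12 plus the acetylide of alkyne acid 22.
4. 12 ⇐ symmetrical enediol ether 1 (decarboxylative asymmetric allylation sets C12; ozonolysis; Z-Wittig). 22 ⇐ L-threitol acetonide 13, whose C5/C6 come from L-tartaric acid (Giese extension, Ohira–Bestmann alkynylation).
5. Ring order: the cyclobutane is carried from 1; ring A is the only ring formed (step 16).

Key step: step 16

Remarks on the chemistry:
- Prostanoid numbering (C1–C20) is used throughout.
- The sense of induction in step 2 is assigned by analogy with 2-alkylcycloalkanone enolates, for which the (S)-ligand places the allyl group on the face that corresponds here to (R); the (R)-ligand is therefore chosen for (S)-5.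
- Compounds 24 and 25 are C9 epimer mixtures and 29 is a C10 epimer mixture; both centres become trigonal later.
- The CIP descriptor at C12 changes from S to R once C10 carries chlorine or C10=C11 is present; the spatial arrangement is unchanged.

## Route

**Step 1**
Reactants: 1 1,2-bis(trimethylsilyloxy)cyclobut-1-ene; 2 allyl chloroformate
Product: 4 allyl 2-(trimethylsilyloxy)cyclobut-1-en-1-yl carbonate, via lithium enolate 3 (not isolated)
Conditions: MeLi (1.0 equiv), THF, 0 °C → rt; TMEDA, then 2, −78 °C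
Reagents that add atoms: none
Why: MeLi cleaves one Si–O bond of the symmetrical enediol bis-silyl ether to a single lithium enolate (no regiochemical question), which the hard chloroformate O-acylates to the enol carbonate (enolate generation from a silyl enol ether, then O-acylation).

**Step 2**
Reactants: 4 allyl 2-(trimethylsilyloxy)cyclobut-1-en-1-yl carbonate
Product: 5 (2S)-2-allyl-2-(trimethylsilyloxy)cyclobutan-1-one
Conditions: Pd2(dba)3 (2.5 mol %), (R)-t-BuPHOX [(R)-4-tert-butyl-2-(2-diphenylphosphinophenyl)-4,5-dihydrooxazole] (6 mol %), THF, 25 °C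
Reagents that add atoms: none
Why: Oxidative addition of zerovalent palladium to the allyl carbonate and loss of CO2 should give an allylpalladium enolate that recombines at the oxygen-bearing enolate carbon within the chiral ligand pocket (decarboxylative asymmetric allylic alkylation, Tsuji–Trost type), setting the quaternary C12 centre under ligand control.

**Step 3**
Reactants: 5 (2S)-2-allyl-2-(trimethylsilyloxy)cyclobutan-1-one
Product: 6 (2S)-2-allyl-2-hydroxycyclobutan-1-one
Conditions: 10% aq. citric acid, THF, 0 °C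
Reagents that add atoms: none
Why: The tertiary trimethylsilyl ether is hydrolysed by mild aqueous acid (silyl ether hydrolysis); base and heat are avoided so that the α-ketol cannot rearrange and scramble C12.

**Step 4**
Reactants: 6 (2S)-2-allyl-2-hydroxycyclobutan-1-one
Product: 7 (2S)-2-allyl-2-(tert-butyldimethylsilyloxy)cyclobutan-1-one
Conditions: TBSOTf, 2,6-lutidine, CH2Cl2, −78 → 0 °C
Reagents that add atoms: tert-butyldimethylsilyl trifluoromethanesulfonate, CC(C)(C)[Si](C)(C)OS(=O)(=O)C(F)(F)F
Why: A silyl triflate with a hindered pyridine base silylates the tertiary alcohol (O-silylation) and gives an ether robust enough for the organometallic, gold and enolate steps that follow.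

**Step 5**
Reactants: 7 (2S)-2-allyl-2-(tert-butyldimethylsilyloxy)cyclobutan-1-one
Product: 9 2-[(1S)-1-(tert-butyldimethylsilyloxy)-2-oxocyclobutyl]acetaldehyde, via ozonide 8 (not isolated)
Conditions: O3, CH2Cl2, −78 °C; PPh3, −78 °C → rt
Reagents that add atoms: ozone, [O-][O+]=O
Why: Ozonolysis with reductive work-up cleaves the terminal alkene to the C14 aldehyde; the ketone and silyl ether are inert to ozone.

**Step 6**
Reactants: 9 2-[(1S)-1-(tert-butyldimethylsilyloxy)-2-oxocyclobutyl]acetaldehyde; 10 hexyltriphenylphosphonium bromide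
Product: 12 (2S)-2-(tert-butyldimethylsilyloxy)-2-[(2Z)-oct-2-en-1-yl]cyclobutan-1-one, via hexylidenetriphenylphosphorane 11 (not isolated)
Conditions: 10, NaHMDS, THF, 0 °C; ylide (1.0 equiv) added to 9, −78 → 0 °C
Reagents that add atoms: none
Why: A non-stabilised ylide under lithium-free conditions should give the 14Z alkene (Wittig olefination), and at −78 °C with one equivalent it should take the aldehyde in preference to the hindered α-quaternary ketone.

**Step 7**
Reactants: 13 (4S,5S)-2,2-dimethyl-1,3-dioxolane-4,5-dimethanol (2,3-O-isopropylidene-L-threitol)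
Product: 15 [(4S,5S)-5-(tert-butyldimethylsilyloxymethyl)-2,2-dimethyl-1,3-dioxolan-4-yl]methanol, via monosodium alkoxide 14 (not isolated)
Conditions: NaH (1.0 equiv), THF, 0 °C; TBSCl (1.0 equiv), rt
Reagents that add atoms: tert-butyldimethylsilyl chloride, CC(C)(C)[Si](C)(C)Cl
Why: Monosilylation of the C2-symmetric diol through its monosodium alkoxide (O-silylation); the two hydroxyls are equivalent, so no stereochemical choice arises.

**Step 8**
Reactants: 15 [(4S,5S)-5-(tert-butyldimethylsilyloxymethyl)-2,2-dimethyl-1,3-dioxolan-4-yl]methanol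
Product: 16 tert-butyl{[(4S,5R)-5-(iodomethyl)-2,2-dimethyl-1,3-dioxolan-4-yl]methoxy}dimethylsilane
Conditions: I2, PPh3, imidazole, CH2Cl2, 0 °C → rt
Reagents that add atoms: iodine, II
Why: Appel-type iodination of the primary alcohol through its alkoxyphosphonium ion; the stereocentres are not touched (the descriptor changes only by CIP priority).

**Step 9**
Reactants: 16 tert-butyl{[(4S,5R)-5-(iodomethyl)-2,2-dimethyl-1,3-dioxolan-4-yl]methoxy}dimethylsilane; 17 methyl acrylate
Product: 18 methyl 4-[(4S,5S)-5-(tert-butyldimethylsilyloxymethyl)-2,2-dimethyl-1,3-dioxolan-4-yl]butanoate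
Conditions: 17 (3 equiv), (Me3Si)3SiH, AIBN (cat.), toluene, 80 °C, slow addition
Reagents that add atoms: none
Why: The primary C4 radical formed by iodine abstraction adds to the acrylate and the adduct radical is reduced by the silane (Giese radical conjugate addition), installing C1–C3 with the ester in one step.

**Step 10**
Reactants: 18 methyl 4-[(4S,5S)-5-(tert-butyldimethylsilyloxymethyl)-2,2-dimethyl-1,3-dioxolan-4-yl]butanoate
Product: 19 methyl 4-[(4S,5S)-5-(hydroxymethyl)-2,2-dimethyl-1,3-dioxolan-4-yl]butanoate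
Conditions: HF·pyridine, pyridine, THF, 0 °C → rt
Reagents that add atoms: none
Why: Buffered fluoride cleaves the primary silyl ether (desilylation) and leaves the acetonide and methyl ester intact.

**Step 11**
Reactants: 19 methyl 4-[(4S,5S)-5-(hydroxymethyl)-2,2-dimethyl-1,3-dioxolan-4-yl]butanoate
Product: 20 methyl 4-[(4S,5R)-5-formyl-2,2-dimethyl-1,3-dioxolan-4-yl]butanoate
Conditions: Dess–Martin periodinane, NaHCO3, CH2Cl2, 0 °C → rt
Reagents that add atoms: none
Why: Buffered Dess–Martin oxidation gives the α-alkoxy aldehyde without epimerisation (oxidation of a primary alcohol).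

**Step 12**
Reactants: 20 methyl 4-[(4S,5R)-5-formyl-2,2-dimethyl-1,3-dioxolan-4-yl]butanoate
Product: 21 methyl 4-[(4S,5S)-5-ethynyl-2,2-dimethyl-1,3-dioxolan-4-yl]butanoate
Conditions: dimethyl (1-diazo-2-oxopropyl)phosphonate, K2CO3, MeOH, 0 °C → rt
Reagents that add atoms: dimethyl (1-diazo-2-oxopropyl)phosphonate, CC(=O)C(=[N+]=[N-])P(=O)(OC)OC
Why: Ohira–Bestmann (Seyferth–Gilbert) homologation converts the aldehyde into the terminal alkyne (C7≡C8) under mild base; the trans-dioxolane is the thermodynamically preferred isomer, so C6 should hold.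

**Step 13**
Reactants: 21 methyl 4-[(4S,5S)-5-ethynyl-2,2-dimethyl-1,3-dioxolan-4-yl]butanoate
Product: 22 4-[(4S,5S)-5-ethynyl-2,2-dimethyl-1,3-dioxolan-4-yl]butanoic acid
Conditions: LiOH, THF/H2O, 0 °C → rt; 1 M HCl to pH 4, 0 °C
Reagents that add atoms: lithium hydroxide, [Li+].[OH-]
Why: Saponification turns the electrophilic methyl ester into a carboxylate, which protects C1 from butyllithium during acetylide formation in step 14.

**Step 14**
Reactants: 22 4-[(4S,5S)-5-ethynyl-2,2-dimethyl-1,3-dioxolan-4-yl]butanoic acid; 12 (2S)-2-(tert-butyldimethylsilyloxy)-2-[(2Z)-oct-2-en-1-yl]cyclobutan-1-one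
Product: 24 4-[(4S,5S)-5-({(2S)-2-(tert-butyldimethylsilyloxy)-1-hydroxy-2-[(2Z)-oct-2-en-1-yl]cyclobutyl}ethynyl)-2,2-dimethyl-1,3-dioxolan-4-yl]butanoic acid (both C9 epimers), via dilithium carboxylate acetylide 23 (not isolated)
Conditions: n-BuLi (2.05 equiv), THF/DMPU, −78 → −40 °C; 12, −78 °C; AcOH quench at −78 °C
Reagents that add atoms: none
Why: The carboxylate/acetylide dianion adds through its acetylide carbon to the strained, highly electrophilic cyclobutanone carbonyl (1,2-addition of a lithium acetylide), forming C8–C9; the C9 configuration is immaterial and the cold quench limits silyl migration from O12 to O9.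

**Step 15**
Reactants: 24 4-[(4S,5S)-5-({(2S)-2-(tert-butyldimethylsilyloxy)-1-hydroxy-2-[(2Z)-oct-2-en-1-yl]cyclobutyl}ethynyl)-2,2-dimethyl-1,3-dioxolan-4-yl]butanoic acid
Product: 25 methyl 4-[(4S,5S)-5-({(2S)-2-(tert-butyldimethylsilyloxy)-1-hydroxy-2-[(2Z)-oct-2-en-1-yl]cyclobutyl}ethynyl)-2,2-dimethyl-1,3-dioxolan-4-yl]butanoate (1-alkynylcyclobutanol; both C9 epimers)
Conditions: Me3SiCHN2, MeOH/toluene, 0 °C
Reagents that add atoms: (trimethylsilyl)diazomethane, C[Si](C)(C)C=[N+]=[N-]
Why: Methylation of the carboxylic acid with (trimethylsilyl)diazomethane in methanol restores the C1 methyl ester (esterification) without touching the tertiary alcohol.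

**Step 16**
Reactants: 25 methyl 4-[(4S,5S)-5-({(2S)-2-(tert-butyldimethylsilyloxy)-1-hydroxy-2-[(2Z)-oct-2-en-1-yl]cyclobutyl}ethynyl)-2,2-dimethyl-1,3-dioxolan-4-yl]butanoate
Product: 26 methyl 4-[(4S,5S)-5-{(E)-[(2S)-2-(tert-butyldimethylsilyloxy)-2-[(2Z)-oct-2-en-1-yl]-5-oxocyclopentylidene]methyl}-2,2-dimethyl-1,3-dioxolan-4-yl]butanoate (10,11-dihydro-10-deschloro skeleton; C12 silyl ether; C5,C6 acetonide)
Conditions: (Ph3P)AuCl (5 mol %), AgSbF6 (5 mol %), CH2Cl2, 0 °C → rt
Reagents that add atoms: none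
Why: Cationic (Ph3P)Au+ (monovalent gold) binds the C7≡C8 alkyne, and the C9–C12 σ bond anti to gold shifts to C8 while the C9 hydroxyl oxygen becomes the ketone, giving a C7 vinyl-gold that is protodeaurated with retention (semipinacol 1,2-alkyl shift driven by release of cyclobutane strain). The closest known reaction type is the gold-catalysed ring expansion of 1-alkynylcyclobutanols to (E)-2-alkylidenecyclopentanones; migration of a silyloxy-bearing quaternary carbon extends the alkyl-substituted cases within that substrate class. Ring A is closed by a four- to five-membered ring enlargement in which the C9–C12 bond adds to C8 in an exo sense with respect to the alkyne. No stereocentre is created: C12 migrates with retention, both C9 epimers converge because C9 becomes trigonal, and anti addition of C12 and gold followed by retentive protodeauration leaves H7 cis to C9, which is the 7E geometry. The step needs C12 to migrate in preference to C10, which the higher migratory aptitude of the more substituted, oxygen-stabilised carbon should secure, and it needs the shift to outrun attack of the C14=C15 alkene on the activated alkyne, which a unimolecular strain-releasing shift next to a hydroxyl donor should do at 0 °C.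

**Step 17**
Reactants: 26 methyl 4-[(4S,5S)-5-{(E)-[(2S)-2-(tert-butyldimethylsilyloxy)-2-[(2Z)-oct-2-en-1-yl]-5-oxocyclopentylidene]methyl}-2,2-dimethyl-1,3-dioxolan-4-yl]butanoate
Product: 29 10-chloro ketone: methyl 4-[(4S,5S)-5-{(E)-[2-(tert-butyldimethylsilyloxy)-4-chloro-2-[(2Z)-oct-2-en-1-yl]-5-oxocyclopentylidene]methyl}-2,2-dimethyl-1,3-dioxolan-4-yl]butanoate (C12 as in 26; C10 epimers), via lithium dienolate 27 (not isolated), via trimethylsilyl dienol ether 28 (not isolated)
Conditions: LiHMDS (1.1 equiv), THF, −78 °C; TMSCl; solvent exchange to pentane, filtration; NCS, THF, −78 → 0 °C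
Reagents that add atoms: N-chlorosuccinimide, O=C1CCC(=O)N1Cl
Why: Kinetic deprotonation can occur only at C10 (C8 has no hydrogen and the ketone is far more acidic than the ester), and the resulting 2-silyloxydiene is chlorinated at its enol ether terminus by NCS (α-chlorination of a silyl enol ether), which avoids over-chlorination.

**Step 18**
Reactants: 29 10-chloro ketone (C10 epimers)
Product: 33 chloro dienone: methyl 4-[(4S,5S)-5-{(E)-[(2R)-2-(tert-butyldimethylsilyloxy)-4-chloro-2-[(2Z)-oct-2-en-1-yl]-5-oxocyclopent-3-en-1-ylidene]methyl}-2,2-dimethyl-1,3-dioxolan-4-yl]butanoate, via lithium chloro enolate 30 (not isolated), via chloro selenide 31 (not isolated), via selenoxide 32 (not isolated)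
Conditions: LiHMDS (1.1 equiv), THF, −78 °C; PhSeCl, −78 °C; then CH2Cl2, pyridine, 30% H2O2 (2 equiv), 0 °C → rt
Reagents that add atoms: none
Why: The chloro enolate is selenenylated at C10, and oxidation to the selenoxide is followed by syn-elimination toward C11, the only carbon with a β-hydrogen (α-selenenylation, then selenoxide elimination), giving the 10-chloro-C10=C11 enone; pyridine and a limited amount of peroxide protect the C14=C15 alkene.

**Step 19**
Reactants: 33 chloro dienone
Product: 34 methyl (5S,6S,7E,12R,14Z)-12-(tert-butyldimethylsilyloxy)-10-chloro-5,6-dihydroxy-9-oxoprosta-7,10,14-trien-1-oate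
Conditions: CSA (0.2 equiv), MeOH, 0 °C → rt; Et3N before concentration
Reagents that add atoms: none
Why: Acid-catalysed transketalisation to methanol removes the acetonide while the hindered tertiary silyl ether stays; the large excess of methanol and neutralisation before concentration keep the 5-hydroxy methyl ester from closing to the δ-lactone.

**Step 20**
Reactants: 34 methyl (5S,6S,7E,12R,14Z)-12-(tert-butyldimethylsilyloxy)-10-chloro-5,6-dihydroxy-9-oxoprosta-7,10,14-trien-1-oate
Product: 35 methyl (5S,6S,7E,12R,14Z)-5,6-diacetoxy-12-(tert-butyldimethylsilyloxy)-10-chloro-9-oxoprosta-7,10,14-trien-1-oate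
Conditions: Ac2O, pyridine, DMAP (cat.), CH2Cl2, 0 °C
Reagents that add atoms: acetic anhydride, CC(=O)OC(C)=O
Why: Nucleophile-catalysed acetylation of the two secondary hydroxyls (O-acylation) while C12–O is still silylated; the low temperature disfavours vinylogous elimination of the C5 acetate.

**Step 21**
Reactants: 35 methyl (5S,6S,7E,12R,14Z)-5,6-diacetoxy-12-(tert-butyldimethylsilyloxy)-10-chloro-9-oxoprosta-7,10,14-trien-1-oate
Product: 36 punaglandin 4, methyl (5S,6S,7E,12R,14Z)-5,6-diacetoxy-10-chloro-12-hydroxy-9-oxoprosta-7,10,14-trien-1-oate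
Conditions: 48% aq. HF, MeCN, 0 °C → rt
Reagents that add atoms: none
Why: Acidic fluoride cleaves the tertiary silyl ether (desilylation); the acetates survive and the C12 carbinol does not ionise because its cation would be conjugated with the electron-poor dienone.

## Compound list

1 | 1,2-bis(trimethylsilyloxy)cyclobut-1-ene | C[Si](C)(C)OC1=C(O[Si](C)(C)C)CC1 | starting material
2 | allyl chloroformate | C=CCOC(=O)Cl | starting material
3 | lithium 2-(trimethylsilyloxy)cyclobut-1-en-1-olate (not isolated) | [Li+].[O-]C1=C(O[Si](C)(C)C)CC1 | intermediate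
4 | allyl 2-(trimethylsilyloxy)cyclobut-1-en-1-yl carbonate | C=CCOC(=O)OC1=C(O[Si](C)(C)C)CC1 | intermediate
5 | (2S)-2-allyl-2-(trimethylsilyloxy)cyclobutan-1-one | C=CC[C@@]1(O[Si](C)(C)C)CCC1=O | intermediate
6 | (2S)-2-allyl-2-hydroxycyclobutan-1-one | C=CC[C@@]1(O)CCC1=O | intermediate
7 | (2S)-2-allyl-2-(tert-butyldimethylsilyloxy)cyclobutan-1-one | C=CC[C@@]1(O[Si](C)(C)C(C)(C)C)CCC1=O | intermediate
8 | ozonide (1,2,4-trioxolane) of 7 (not isolated) | C1(OCOO1)C[C@@]2(O[Si](C)(C)C(C)(C)C)CCC2=O | intermediate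
9 | 2-[(1S)-1-(tert-butyldimethylsilyloxy)-2-oxocyclobutyl]acetaldehyde | O=CC[C@@]1(O[Si](C)(C)C(C)(C)C)CCC1=O | intermediate
10 | hexyltriphenylphosphonium bromide | CCCCCC[P+](c1ccccc1)(c1ccccc1)c1ccccc1.[Br-] | starting material
11 | hexylidenetriphenylphosphorane (not isolated) | CCCCCC=P(c1ccccc1)(c1ccccc1)c1ccccc1 | intermediate
12 | (2S)-2-(tert-butyldimethylsilyloxy)-2-[(2Z)-oct-2-en-1-yl]cyclobutan-1-one | CCCCC/C=C\C[C@@]1(O[Si](C)(C)C(C)(C)C)CCC1=O | intermediate
13 | (4S,5S)-2,2-dimethyl-1,3-dioxolane-4,5-dimethanol (2,3-O-isopropylidene-L-threitol) | OC[C@@H]1OC(C)(C)O[C@H]1CO | starting material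
14 | monosodium alkoxide of 13 (not isolated) | [Na+].[O-]C[C@@H]1OC(C)(C)O[C@H]1CO | intermediate
15 | [(4S,5S)-5-(tert-butyldimethylsilyloxymethyl)-2,2-dimethyl-1,3-dioxolan-4-yl]methanol | CC(C)(C)[Si](C)(C)OC[C@@H]1OC(C)(C)O[C@H]1CO | intermediate
16 | tert-butyl{[(4S,5R)-5-(iodomethyl)-2,2-dimethyl-1,3-dioxolan-4-yl]methoxy}dimethylsilane | CC(C)(C)[Si](C)(C)OC[C@@H]1OC(C)(C)O[C@H]1CI | intermediate
17 | methyl acrylate | C=CC(=O)OC | starting material
18 | methyl 4-[(4S,5S)-5-(tert-butyldimethylsilyloxymethyl)-2,2-dimethyl-1,3-dioxolan-4-yl]butanoate | CC(C)(C)[Si](C)(C)OC[C@@H]1OC(C)(C)O[C@H]1CCCC(=O)OC | intermediate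
19 | methyl 4-[(4S,5S)-5-(hydroxymethyl)-2,2-dimethyl-1,3-dioxolan-4-yl]butanoate | OC[C@@H]1OC(C)(C)O[C@H]1CCCC(=O)OC | intermediate
20 | methyl 4-[(4S,5R)-5-formyl-2,2-dimethyl-1,3-dioxolan-4-yl]butanoate | O=C[C@@H]1OC(C)(C)O[C@H]1CCCC(=O)OC | intermediate
21 | methyl 4-[(4S,5S)-5-ethynyl-2,2-dimethyl-1,3-dioxolan-4-yl]butanoate | C#C[C@@H]1OC(C)(C)O[C@H]1CCCC(=O)OC | intermediate
22 | 4-[(4S,5S)-5-ethynyl-2,2-dimethyl-1,3-dioxolan-4-yl]butanoic acid | C#C[C@@H]1OC(C)(C)O[C@H]1CCCC(=O)O | intermediate
23 | dilithium carboxylate acetylide of 22 (not isolated) | [Li+].[Li+].[C-]#C[C@@H]1OC(C)(C)O[C@H]1CCCC(=O)[O-] | intermediate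
24 | alkynylcyclobutanol acid (C9 epimers) | CCCCC/C=C\C[C@@]1(O[Si](C)(C)C(C)(C)C)CCC1(O)C#C[C@@H]2OC(C)(C)O[C@H]2CCCC(=O)O | intermediate
25 | 1-alkynylcyclobutanol methyl ester, key-step precursor (C9 epimers) | CCCCC/C=C\C[C@@]1(O[Si](C)(C)C(C)(C)C)CCC1(O)C#C[C@@H]2OC(C)(C)O[C@H]2CCCC(=O)OC | intermediate
26 | ring-expanded (7E)-enone, 10,11-dihydro-10-deschloro skeleton (C12 silyl ether, C5,C6 acetonide) | CCCCC/C=C\C[C@@]1(O[Si](C)(C)C(C)(C)C)CCC(=O)/C1=C/[C@@H]2OC(C)(C)O[C@H]2CCCC(=O)OC | intermediate
27 | lithium C9–C10 dienolate of 26 (not isolated) | CCCCC/C=C\C[C@@]1(O[Si](C)(C)C(C)(C)C)CC=C([O-])/C1=C/[C@@H]2OC(C)(C)O[C@H]2CCCC(=O)OC.[Li+] | intermediate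
28 | trimethylsilyl dienol ether of 26 (not isolated) | CCCCC/C=C\C[C@@]1(O[Si](C)(C)C(C)(C)C)CC=C(O[Si](C)(C)C)/C1=C/[C@@H]2OC(C)(C)O[C@H]2CCCC(=O)OC | intermediate
29 | 10-chloro ketone (C10 epimers) | CCCCC/C=C\C[C@@]1(O[Si](C)(C)C(C)(C)C)CC(Cl)C(=O)/C1=C/[C@@H]2OC(C)(C)O[C@H]2CCCC(=O)OC | intermediate
30 | lithium chloro enolate of 29 (not isolated) | CCCCC/C=C\C[C@@]1(O[Si](C)(C)C(C)(C)C)CC(Cl)=C([O-])/C1=C/[C@@H]2OC(C)(C)O[C@H]2CCCC(=O)OC.[Li+] | intermediate
31 | 10-chloro-10-(phenylseleno) ketone (not isolated) | CCCCC/C=C\C[C@@]1(O[Si](C)(C)C(C)(C)C)CC(Cl)([Se]c3ccccc3)C(=O)/C1=C/[C@@H]2OC(C)(C)O[C@H]2CCCC(=O)OC | intermediate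
32 | selenoxide of 31 (not isolated) | CCCCC/C=C\C[C@@]1(O[Si](C)(C)C(C)(C)C)CC(Cl)([Se](=O)c3ccccc3)C(=O)/C1=C/[C@@H]2OC(C)(C)O[C@H]2CCCC(=O)OC | intermediate
33 | chloro dienone (C12 silyl ether, C5,C6 acetonide) | CCCCC/C=C\C[C@@]1(O[Si](C)(C)C(C)(C)C)C=C(Cl)C(=O)/C1=C/[C@@H]2OC(C)(C)O[C@H]2CCCC(=O)OC | intermediate
34 | methyl (5S,6S,7E,12R,14Z)-12-(tert-butyldimethylsilyloxy)-10-chloro-5,6-dihydroxy-9-oxoprosta-7,10,14-trien-1-oate | CCCCC/C=C\C[C@@]1(O[Si](C)(C)C(C)(C)C)C=C(Cl)C(=O)/C1=C/[C@H](O)[C@H](CCCC(=O)OC)O | intermediate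
35 | methyl (5S,6S,7E,12R,14Z)-5,6-diacetoxy-12-(tert-butyldimethylsilyloxy)-10-chloro-9-oxoprosta-7,10,14-trien-1-oate | CCCCC/C=C\C[C@@]1(O[Si](C)(C)C(C)(C)C)C=C(Cl)C(=O)/C1=C/[C@H](OC(C)=O)[C@H](CCCC(=O)OC)OC(C)=O | intermediate
36 | punaglandin 4 | CCCCC/C=C\C[C@@]1(O)C=C(Cl)C(=O)/C1=C/[C@H](OC(C)=O)[C@H](CCCC(=O)OC)OC(C)=O | target

## Step count and risks

Total: 21 steps. Longest linear sequence: 15 steps (steps 7–21, from 13).

**Step 16 (gold-triggered ring expansion).** The activated alkyne may be diverted into enyne cycloisomerisation with the C14=C15 alkene, the catalyst may be lost to the propargylic acetal oxygen, or the C10 methylene may migrate instead of C12. The fallback sets out from 25 and returns at 26, forming the same C8–C12 bond by an epoxy-alcohol semipinacol without gold. Semihydrogenation of 25 (H2, Pd/CaCO3 poisoned with Pb(OAc)2, quinoline) would give the (Z)-alkenylcyclobutanol F1. Hydroxyl-directed epoxidation (VO(acac)2, t-BuOOH), which should spare the isolated alkene, would give the epoxy alcohol F2. BF3·OEt2 at −78 °C would open the epoxide at C8 with concerted shift of C12 from C9 to C8, giving the β-hydroxy ketone F3. Mesylation (MsCl, Et3N) to the mesylate F4 and elimination with DBU would then give 26.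

**Step 2 (decarboxylative asymmetric allylation).** Facial selectivity may be poor, or its sense opposite to the analogy, on an enolate whose exocyclic substituent is a silyloxy group. The fallback sets out from 4 and returns at 7 by resolution in place of asymmetric catalysis. Allylation of 4 with achiral Pd(PPh3)4 in THF would give racemic 2-allyl-2-(trimethylsilyloxy)cyclobutanone F5. The conditions of steps 3 and 4 would convert it into the racemic ketol F6 and the racemic silyl ether F7. Preparative HPLC on a chiral stationary phase would deliver 7 and set aside its (R)-enantiomer F8. Minor amounts of the wrong C12 configuration that pass this point are also removed later, because coupling with enantiopure 22 turns them into diastereomers.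

**Step 18 (selenenylation and selenoxide elimination).** Selenenylation of the hindered chloro enolate may be incomplete, or the peroxide-derived seleninic species may epoxidise the C14=C15 alkene. The fallback sets out from 29 and returns at 33 by dehydrohalogenation. The enolate 30 (LiHMDS, THF, −78 °C) would be brominated with N-bromosuccinimide to the 10-bromo-10-chloro ketone F9. Loss of hydrogen bromide toward C11 (Li2CO3, LiBr, DMF, 60–80 °C) would give 33, bromide leaving in preference to chloride.

## Further compounds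

F1 | step 16 | (Z)-alkenylcyclobutanol from semihydrogenation of 25 | CCCCC/C=C\C[C@@]1(O[Si](C)(C)C(C)(C)C)CCC1(O)/C=C\[C@@H]2OC(C)(C)O[C@H]2CCCC(=O)OC
F2 | step 16 | C7,C8-epoxy cyclobutanol | CCCCC/C=C\C[C@@]1(O[Si](C)(C)C(C)(C)C)CCC1(O)C3OC3[C@@H]2OC(C)(C)O[C@H]2CCCC(=O)OC
F3 | step 16 | ring-expanded 7-hydroxy ketone (β-hydroxy ketone) | CCCCC/C=C\C[C@@]1(O[Si](C)(C)C(C)(C)C)CCC(=O)C1C(O)[C@@H]2OC(C)(C)O[C@H]2CCCC(=O)OC
F4 | step 16 | 7-mesylate of F3 | CCCCC/C=C\C[C@@]1(O[Si](C)(C)C(C)(C)C)CCC(=O)C1C(OS(C)(=O)=O)[C@@H]2OC(C)(C)O[C@H]2CCCC(=O)OC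
F5 | step 2 | racemic 2-allyl-2-(trimethylsilyloxy)cyclobutan-1-one | C=CCC1(O[Si](C)(C)C)CCC1=O
F6 | step 2 | racemic 2-allyl-2-hydroxycyclobutan-1-one | C=CCC1(O)CCC1=O
F7 | step 2 | racemic 2-allyl-2-(tert-butyldimethylsilyloxy)cyclobutan-1-one | C=CCC1(O[Si](C)(C)C(C)(C)C)CCC1=O
F8 | step 2 | (2R)-2-allyl-2-(tert-butyldimethylsilyloxy)cyclobutan-1-one | C=CC[C@]1(O[Si](C)(C)C(C)(C)C)CCC1=O
F9 | step 18 | 10-bromo-10-chloro ketone | CCCCC/C=C\C[C@@]1(O[Si](C)(C)C(C)(C)C)CC(Cl)(Br)C(=O)/C1=C/[C@@H]2OC(C)(C)O[C@H]2CCCC(=O)OC
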